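Everything rests on making ring B' of the flavone half from acyclic carbons, so that the C3'–C3''' biaryl link is not a cross-coupling product but the former benzylic C–C bond of an arylacetic acid. Ring B' has its hydroxyl at C4''', ring B ortho to it at C3''' and the flavone carbon para at C1'''; a 4-aryl-1-methoxy-3-silyloxydiene plus methyl propiolate maps onto exactly this 1,2,4-pattern. One cycloaddition/aromatisation forms C2'''–C3''' and C1'''–C6''' and leaves two distinguishable rings: one with ester and free phenol, the other with bromide and benzyl ether. The precursor is a benzyl-protected bromoaryl diene bearing a robust tert-butyldimethylsilyl enol ether.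

Key step: step 7

Assumption: locants C1'–C6' denote ring B of the flavanone half and C1'''–C6''' ring B' of the flavone half.
Assumption: the facial sense of the pyridine–oxazoline palladium catalyst on the chromone is taken from its behaviour with cyclic enones ((S)-ligand gives (R)-product), so the (R)-ligand is specified for the (2S)-flavanone; if an assay on a model shows the opposite sense, the antipodal ligand is used.

Step 1
Reactants: 1 2-hydroxyphenylacetic acid
Product: 2 2-(5-bromo-2-hydroxyphenyl)acetic acid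
Conditions: N-bromosuccinimide (1.0 equiv), MeCN, 0 °C to rt
Reagents that add atoms: N-bromosuccinimide, O=C1CCC(=O)N1Br
Why: Electrophilic aromatic bromination, in which the free hydroxyl should direct the single bromine to the unhindered para position C5.

Step 2
Reactants: 2 2-(5-bromo-2-hydroxyphenyl)acetic acid
Product: 3 benzyl 2-[2-(benzyloxy)-5-bromophenyl]acetate
Conditions: BnBr (2.3 equiv), K2CO3, DMF, 50 °C
Reagents that add atoms: benzyl bromide, BrCc1ccccc1
Why: Williamson ether synthesis with concurrent carboxylate O-alkylation, both simple SN2 reactions under a base too weak to enolise the ester.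

Step 3
Reactants: 3 benzyl 2-[2-(benzyloxy)-5-bromophenyl]acetate
Product: 4 2-[2-(benzyloxy)-5-bromophenyl]-N-methoxy-N-methylacetamide
Conditions: MeNH(OMe)·HCl (1.5 equiv), i-PrMgCl (3.0 equiv), THF, −20 to 0 °C
Reagents that add atoms: N,O-dimethylhydroxylamine hydrochloride, CNOC.Cl
Why: Aminolysis of the ester by the chloromagnesium amide of N,O-dimethylhydroxylamine (Weinreb amide formation), at a temperature where the aryl bromide should not undergo halogen–magnesium exchange.

Step 4
Reactants: 4 2-[2-(benzyloxy)-5-bromophenyl]-N-methoxy-N-methylacetamide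
Product: 5 1-[2-(benzyloxy)-5-bromophenyl]but-3-yn-2-one
Conditions: HC≡CMgBr (2.5 equiv), THF, 0 °C; poured into cold 1 M HCl
Reagents that add atoms: ethynylmagnesium bromide, C#C[Mg]Br
Why: Weinreb ketone synthesis, in which the chelated tetrahedral adduct prevents over-addition, the weakly basic acetylide spares the benzylic protons and the aryl bromide, and the acidic quench keeps the released amine from adding to the ynone.

Step 5
Reactants: 5 1-[2-(benzyloxy)-5-bromophenyl]but-3-yn-2-one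
Product: 6 (E)-1-[2-(benzyloxy)-5-bromophenyl]-4-methoxybut-3-en-2-one
Conditions: MeOH, DABCO (10 mol%), 0 °C to rt
Reagents that add atoms: methanol, CO
Why: Amine-catalysed oxa-Michael addition of methanol to the terminal ynone, which should stop at mono-addition and give the thermodynamically preferred (E)-beta-methoxy enone.

Step 6
Reactants: 6 (E)-1-[2-(benzyloxy)-5-bromophenyl]-4-methoxybut-3-en-2-one
Product: 7 (1E,3Z)-4-[2-(benzyloxy)-5-bromophenyl]-3-[(tert-butyldimethylsilyl)oxy]-1-methoxybuta-1,3-diene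
Conditions: t-BuMe2SiOTf (1.2 equiv), Et3N (2 equiv), Et2O, 0 °C
Reagents that add atoms: tert-butyldimethylsilyl trifluoromethanesulfonate, CC(C)(C)[Si](C)(C)OS(=O)(=O)C(F)(F)F
Why: Soft enolisation to the silyl enol ether, possible only at the benzylic CH2 and expected to give the aryl-conjugated (Z)-isomer (aryl cis to silyloxy, away from the methoxyvinyl arm).

Step 7
Reactants: 7 (1E,3Z)-4-[2-(benzyloxy)-5-bromophenyl]-3-[(tert-butyldimethylsilyl)oxy]-1-methoxybuta-1,3-diene; 8 methyl propiolate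
Product: 11 methyl 3-[2-(benzyloxy)-5-bromophenyl]-4-hydroxybenzoate, via cycloadduct 9 (not isolated), via aryl silyl ether 10 (not isolated)
Conditions: 8 (3 equiv), toluene, 110 °C, sealed tube; then Bu4NF, THF, 0 °C; aq. NH4Cl
Reagents that add atoms: none
Why: A thermal, concerted but asynchronous normal-demand [4+2] cycloaddition should join the aryl-bearing diene terminus to the propiolate beta-carbon (C3'''–C2''') and the methoxy-bearing terminus to the alpha-carbon (C6'''–C1'''), giving cyclohexa-1,4-diene 9. Adduct 9 should lose methanol to aryl silyl ether 10 and fluoride then frees the phenol, while any 9 left over converges on the same phenol by desilylation, beta-elimination of methoxide and tautomerisation. The closest known reaction type is the Diels–Alder reaction of 1-alkoxy-3-silyloxy-1,3-dienes with acetylenic esters followed by elimination to 4-hydroxybenzoates. Ring B' is closed by intermolecular [4+2] cycloaddition (four diene carbons plus two alkyne carbons), and aromatisation erases the two transient sp3 centres, so no stereocentre needs control. The selectivity required is regiochemical (ester para and ring B ortho to the new hydroxyl) and is secured by the matched polarisation of the doubly donor-substituted diene and the propiolate. The (3Z) geometry keeps the aryl group outside the s-cis diene, and the benzyl ether and bromide are inert to heat and fluoride.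

Step 8
Reactants: 11 methyl 3-[2-(benzyloxy)-5-bromophenyl]-4-hydroxybenzoate
Product: 12 methyl 4-(benzyloxy)-3-[2-(benzyloxy)-5-bromophenyl]benzoate
Conditions: BnBr (1.2 equiv), K2CO3, DMF, rt
Reagents that add atoms: benzyl bromide, BrCc1ccccc1
Why: Williamson ether synthesis on the only free phenol, giving both biaryl oxygens the same acid- and base-stable protecting group.

Step 9
Reactants: 13 2',4',6'-trihydroxyacetophenone
Product: 14 1-[2,4-bis(benzyloxy)-6-hydroxyphenyl]ethan-1-one
Conditions: BnBr (2.05 equiv), K2CO3, acetone, reflux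
Reagents that add atoms: benzyl bromide, BrCc1ccccc1
Why: Williamson ether synthesis that should stop at the dibenzyl ether because the last ortho hydroxyl is deactivated by its hydrogen bond to the acetyl carbonyl.

Step 10
Reactants: 12 methyl 4-(benzyloxy)-3-[2-(benzyloxy)-5-bromophenyl]benzoate; 14 1-[2,4-bis(benzyloxy)-6-hydroxyphenyl]ethan-1-one
Product: 15 1-[2,4-bis(benzyloxy)-6-hydroxyphenyl]-3-{4-(benzyloxy)-3-[2-(benzyloxy)-5-bromophenyl]phenyl}propane-1,3-dione
Conditions: 14 (1.3 equiv), LiN(SiMe3)2 (4 equiv), THF, −78 °C to rt; 1 M HCl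
Reagents that add atoms: none
Why: Crossed Claisen condensation of the lithium phenoxide-enolate of 14 with the non-enolisable methyl ester, driven to completion by deprotonation of the 1,3-diketone formed.

Step 11
Reactants: 15 1-[2,4-bis(benzyloxy)-6-hydroxyphenyl]-3-{4-(benzyloxy)-3-[2-(benzyloxy)-5-bromophenyl]phenyl}propane-1,3-dione
Product: 16 5,7-bis(benzyloxy)-2-{4-(benzyloxy)-3-[2-(benzyloxy)-5-bromophenyl]phenyl}-4H-chromen-4-one
Conditions: TsOH·H2O (20 mol%), toluene, 80 °C
Reagents that add atoms: none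
Why: Acid-catalysed cyclodehydration of the 2-hydroxyaryl 1,3-diketone (hemiketal formation, then loss of water), the closing stage of the Baker–Venkataraman flavone synthesis, under conditions mild enough for benzyl ethers.

Step 12
Reactants: 16 5,7-bis(benzyloxy)-2-{4-(benzyloxy)-3-[2-(benzyloxy)-5-bromophenyl]phenyl}-4H-chromen-4-one
Product: 17 (4-(benzyloxy)-3-{2-(benzyloxy)-5-[5,7-bis(benzyloxy)-4-oxo-4H-chromen-2-yl]phenyl}phenyl)boronic acid
Conditions: B2(OH)4 (3 equiv), PdCl(2'-aminobiphenyl-2-yl)(XPhos) (2 mol%), XPhos (4 mol%), KOAc (3 equiv), EtOH/THF, 80 °C; dilute aq. HCl work-up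
Reagents that add atoms: tetrahydroxydiboron, OB(O)B(O)O
Why: Miyaura borylation of the aryl bromide with tetrahydroxydiboron, which should deliver the free boronic acid directly and tolerate the flavone carbonyl and the benzyl ethers.

Step 13
Reactants: 14 1-[2,4-bis(benzyloxy)-6-hydroxyphenyl]ethan-1-one
Product: 19 5,7-bis(benzyloxy)-4H-chromen-4-one, via enaminone 18 (not isolated)
Conditions: Me2NCH(OMe)2 (3 equiv), toluene, 100 °C; then conc. HCl, CH2Cl2, 40 °C
Reagents that add atoms: N,N-dimethylformamide dimethyl acetal, COC(OC)N(C)C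
Why: Condensation of the methyl ketone with the formamide acetal gives the enaminone, and acid-promoted addition of the phenol with elimination of dimethylamine closes the pyranone (enaminone chromone synthesis).

Step 14
Reactants: 17 (4-(benzyloxy)-3-{2-(benzyloxy)-5-[5,7-bis(benzyloxy)-4-oxo-4H-chromen-2-yl]phenyl}phenyl)boronic acid; 19 5,7-bis(benzyloxy)-4H-chromen-4-one
Product: 20 (2S)-5,7-bis(benzyloxy)-2-(4-(benzyloxy)-3-{2-(benzyloxy)-5-[5,7-bis(benzyloxy)-4-oxo-4H-chromen-2-yl]phenyl}phenyl)-2,3-dihydro-4H-chromen-4-one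
Conditions: 19 (3 equiv), Pd(OCOCF3)2 (10 mol%), (R)-4-tert-butyl-2-(pyridin-2-yl)-4,5-dihydrooxazole (12 mol%), NH4PF6 (30 mol%), H2O (5 equiv), ClCH2CH2Cl, 60 °C
Reagents that add atoms: none
Why: Palladium-catalysed asymmetric conjugate addition of an arylboronic acid to a chromone, in which the cationic aryl–palladium species should insert C2=C3 on the face left open by the ligand tert-butyl group to set C2 as (S), and base-free protonolysis of the palladium enolate avoids ring opening, while the 2-aryl-substituted flavone enone is too hindered to compete.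

Step 15
Reactants: 20 (2S)-5,7-bis(benzyloxy)-2-(4-(benzyloxy)-3-{2-(benzyloxy)-5-[5,7-bis(benzyloxy)-4-oxo-4H-chromen-2-yl]phenyl}phenyl)-2,3-dihydro-4H-chromen-4-one
Product: 21 (2S)-2-{3-[5-(5,7-dihydroxy-4-oxo-4H-chromen-2-yl)-2-hydroxyphenyl]-4-hydroxyphenyl}-5,7-dihydroxy-2,3-dihydro-4H-chromen-4-one
Conditions: H2 (1 atm), Pd/C (10%), THF/MeOH, rt, stopped after six equivalents of uptake
Reagents that add atoms: none
Why: Hydrogenolysis of the six benzyl aryl ethers under neutral conditions, which should spare the flavone C2=C3 bond and the flavanone ring and cannot racemise C2 because no acid or base is present to open the ring.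

Compound list
1 | 2-hydroxyphenylacetic acid | OC(=O)Cc1ccccc1O | starting material
2 | 2-(5-bromo-2-hydroxyphenyl)acetic acid | OC(=O)Cc1cc(Br)ccc1O | intermediate
3 | benzyl 2-[2-(benzyloxy)-5-bromophenyl]acetate | O=C(Cc1cc(Br)ccc1OCc1ccccc1)OCc1ccccc1 | intermediate
4 | 2-[2-(benzyloxy)-5-bromophenyl]-N-methoxy-N-methylacetamide | CON(C)C(=O)Cc1cc(Br)ccc1OCc1ccccc1 | intermediate
5 | 1-[2-(benzyloxy)-5-bromophenyl]but-3-yn-2-one | C#CC(=O)Cc1cc(Br)ccc1OCc1ccccc1 | intermediate
6 | (E)-1-[2-(benzyloxy)-5-bromophenyl]-4-methoxybut-3-en-2-one | CO/C=C/C(=O)Cc1cc(Br)ccc1OCc1ccccc1 | intermediate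
7 | (1E,3Z)-4-[2-(benzyloxy)-5-bromophenyl]-3-[(tert-butyldimethylsilyl)oxy]-1-methoxybuta-1,3-diene | CO/C=C/C(=C/c1cc(Br)ccc1OCc1ccccc1)O[Si](C)(C)C(C)(C)C | intermediate
8 | methyl propiolate | C#CC(=O)OC | starting material
9 | methyl cis-3-[2-(benzyloxy)-5-bromophenyl]-4-[(tert-butyldimethylsilyl)oxy]-6-methoxycyclohexa-1,4-diene-1-carboxylate (racemic cycloadduct, one enantiomer drawn) | COC(=O)C1=C[C@@H](c2cc(Br)ccc2OCc2ccccc2)C(O[Si](C)(C)C(C)(C)C)=C[C@H]1OC | intermediate (not isolated)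
10 | methyl 3-[2-(benzyloxy)-5-bromophenyl]-4-[(tert-butyldimethylsilyl)oxy]benzoate | COC(=O)c1ccc(O[Si](C)(C)C(C)(C)C)c(-c2cc(Br)ccc2OCc2ccccc2)c1 | intermediate (not isolated)
11 | methyl 3-[2-(benzyloxy)-5-bromophenyl]-4-hydroxybenzoate | COC(=O)c1ccc(O)c(-c2cc(Br)ccc2OCc2ccccc2)c1 | intermediate
12 | methyl 4-(benzyloxy)-3-[2-(benzyloxy)-5-bromophenyl]benzoate | COC(=O)c1ccc(OCc2ccccc2)c(-c2cc(Br)ccc2OCc2ccccc2)c1 | intermediate
13 | 2',4',6'-trihydroxyacetophenone | CC(=O)c1c(O)cc(O)cc1O | starting material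
14 | 1-[2,4-bis(benzyloxy)-6-hydroxyphenyl]ethan-1-one | CC(=O)c1c(O)cc(OCc2ccccc2)cc1OCc1ccccc1 | intermediate
15 | 1-[2,4-bis(benzyloxy)-6-hydroxyphenyl]-3-{4-(benzyloxy)-3-[2-(benzyloxy)-5-bromophenyl]phenyl}propane-1,3-dione | O=C(CC(=O)c1ccc(OCc2ccccc2)c(-c2cc(Br)ccc2OCc2ccccc2)c1)c1c(O)cc(OCc2ccccc2)cc1OCc1ccccc1 | intermediate
16 | 5,7-bis(benzyloxy)-2-{4-(benzyloxy)-3-[2-(benzyloxy)-5-bromophenyl]phenyl}-4H-chromen-4-one | O=c1cc(-c2ccc(OCc3ccccc3)c(-c3cc(Br)ccc3OCc3ccccc3)c2)oc2cc(OCc3ccccc3)cc(OCc3ccccc3)c12 | intermediate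
17 | (4-(benzyloxy)-3-{2-(benzyloxy)-5-[5,7-bis(benzyloxy)-4-oxo-4H-chromen-2-yl]phenyl}phenyl)boronic acid | OB(O)c1ccc(OCc2ccccc2)c(-c2cc(-c3cc(=O)c4c(OCc5ccccc5)cc(OCc5ccccc5)cc4o3)ccc2OCc2ccccc2)c1 | intermediate
18 | (E)-1-[2,4-bis(benzyloxy)-6-hydroxyphenyl]-3-(dimethylamino)prop-2-en-1-one | CN(C)/C=C/C(=O)c1c(O)cc(OCc2ccccc2)cc1OCc1ccccc1 | intermediate (not isolated)
19 | 5,7-bis(benzyloxy)-4H-chromen-4-one | O=c1ccoc2cc(OCc3ccccc3)cc(OCc3ccccc3)c12 | intermediate
20 | (2S)-5,7-bis(benzyloxy)-2-(4-(benzyloxy)-3-{2-(benzyloxy)-5-[5,7-bis(benzyloxy)-4-oxo-4H-chromen-2-yl]phenyl}phenyl)-2,3-dihydro-4H-chromen-4-one | O=C1C[C@@H](c2ccc(OCc3ccccc3)c(-c3cc(-c4cc(=O)c5c(OCc6ccccc6)cc(OCc6ccccc6)cc5o4)ccc3OCc3ccccc3)c2)Oc2cc(OCc3ccccc3)cc(OCc3ccccc3)c21 | intermediate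
21 | (2S)-2-{3-[5-(5,7-dihydroxy-4-oxo-4H-chromen-2-yl)-2-hydroxyphenyl]-4-hydroxyphenyl}-5,7-dihydroxy-2,3-dihydro-4H-chromen-4-one | O=C1C[C@@H](c2ccc(O)c(-c3cc(-c4cc(=O)c5c(O)cc(O)cc5o4)ccc3O)c2)Oc2cc(O)cc(O)c21 | target

Total step count: 15. Longest linear sequence: 13 (steps 1–8, 10, 11, 12, 14, 15).

Steps most likely to fail

Step 7. The cycloaddition may stall because bond formation at the aryl-substituted diene terminus is slow, while the silyl enol ether hydrolyses back to the enone and the propiolate oligomerises on long heating. The fallback changes the diene class and sets out from ynone 5. Conjugate addition of dimethylamine (Me2NH, THF, 0 °C) should give (E)-1-[2-(benzyloxy)-5-bromophenyl]-4-(dimethylamino)but-3-en-2-one F1. Silylation (NaN(SiMe3)2, t-BuMe2SiCl, THF, −78 °C) should give the 1-amino-3-silyloxydiene (1E,3Z)-4-[2-(benzyloxy)-5-bromophenyl]-3-[(tert-butyldimethylsilyl)oxy]-N,N-dimethylbuta-1,3-dien-1-amine F2, which is far more electron-rich and should add 8 with the same regiochemistry near room temperature. The adduct is racemic methyl cis-3-[2-(benzyloxy)-5-bromophenyl]-4-[(tert-butyldimethylsilyl)oxy]-6-(dimethylamino)cyclohexa-1,4-diene-1-carboxylate F3. Loss of dimethylamine on mild acid treatment should give aryl silyl ether 10, and fluoride brings the sequence back to the route at 11.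

Step 14. The electron-rich boronic acid, used here as the limiting partner, may protodeboronate faster than the aryl–palladium species inserts, and facial selectivity on the 5,7-dialkoxychromone may be insufficient. The fallback forms the C2–O1 bond instead of the C2–C1' bond and sets out from bromide 16. Palladium-catalysed formylation (Pd(OAc)2, di(1-adamantyl)-n-butylphosphine, TMEDA, CO/H2, toluene, 100 °C) should give 4-(benzyloxy)-3-{2-(benzyloxy)-5-[5,7-bis(benzyloxy)-4-oxo-4H-chromen-2-yl]phenyl}benzaldehyde F4. Claisen–Schmidt condensation with 14 (KOH, EtOH/THF, rt) should give the chalcone (E)-1-[2,4-bis(benzyloxy)-6-hydroxyphenyl]-3-(4-(benzyloxy)-3-{2-(benzyloxy)-5-[5,7-bis(benzyloxy)-4-oxo-4H-chromen-2-yl]phenyl}phenyl)prop-2-en-1-one F5. Intramolecular oxa-Michael cyclisation (NaOAc, EtOH, reflux) should give racemic 5,7-bis(benzyloxy)-2-(4-(benzyloxy)-3-{2-(benzyloxy)-5-[5,7-bis(benzyloxy)-4-oxo-4H-chromen-2-yl]phenyl}phenyl)-2,3-dihydro-4H-chromen-4-one F6. Preparative HPLC on a cellulose tris(3,5-dimethylphenylcarbamate) phase should separate the (2R)-enantiomer (2R)-5,7-bis(benzyloxy)-2-(4-(benzyloxy)-3-{2-(benzyloxy)-5-[5,7-bis(benzyloxy)-4-oxo-4H-chromen-2-yl]phenyl}phenyl)-2,3-dihydro-4H-chromen-4-one F7 from the (2S)-enantiomer, which is 20, where the route resumes.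

Step 10. The para-alkoxy-deactivated ester may be acylated only partly, with proton transfer returning the acetophenone. The fallback makes the same C–C bond intramolecularly and sets out from ester 12. Saponification (LiOH, THF/MeOH/H2O, 50 °C) should give 4-(benzyloxy)-3-[2-(benzyloxy)-5-bromophenyl]benzoic acid F8. Esterification with the phenol of 14 (EDC·HCl, DMAP, CH2Cl2, rt) should give 2-acetyl-3,5-bis(benzyloxy)phenyl 4-(benzyloxy)-3-[2-(benzyloxy)-5-bromophenyl]benzoate F9. Baker–Venkataraman rearrangement (KOH, pyridine, 50 °C) should then transfer the aroyl group from oxygen to the acetyl carbon and return the route at diketone 15.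

Further compounds
F1 | step 7 | (E)-1-[2-(benzyloxy)-5-bromophenyl]-4-(dimethylamino)but-3-en-2-one | CN(C)/C=C/C(=O)Cc1cc(Br)ccc1OCc1ccccc1
F2 | step 7 | (1E,3Z)-4-[2-(benzyloxy)-5-bromophenyl]-3-[(tert-butyldimethylsilyl)oxy]-N,N-dimethylbuta-1,3-dien-1-amine | CN(C)/C=C/C(=C/c1cc(Br)ccc1OCc1ccccc1)O[Si](C)(C)C(C)(C)C
F3 | step 7 | methyl cis-3-[2-(benzyloxy)-5-bromophenyl]-4-[(tert-butyldimethylsilyl)oxy]-6-(dimethylamino)cyclohexa-1,4-diene-1-carboxylate (racemic, one enantiomer drawn) | COC(=O)C1=C[C@@H](c2cc(Br)ccc2OCc2ccccc2)C(O[Si](C)(C)C(C)(C)C)=C[C@H]1N(C)C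
F4 | step 14 | 4-(benzyloxy)-3-{2-(benzyloxy)-5-[5,7-bis(benzyloxy)-4-oxo-4H-chromen-2-yl]phenyl}benzaldehyde | O=Cc1ccc(OCc2ccccc2)c(-c2cc(-c3cc(=O)c4c(OCc5ccccc5)cc(OCc5ccccc5)cc4o3)ccc2OCc2ccccc2)c1
F5 | step 14 | (E)-1-[2,4-bis(benzyloxy)-6-hydroxyphenyl]-3-(4-(benzyloxy)-3-{2-(benzyloxy)-5-[5,7-bis(benzyloxy)-4-oxo-4H-chromen-2-yl]phenyl}phenyl)prop-2-en-1-one | O=C(/C=C/c1ccc(OCc2ccccc2)c(-c2cc(-c3cc(=O)c4c(OCc5ccccc5)cc(OCc5ccccc5)cc4o3)ccc2OCc2ccccc2)c1)c1c(O)cc(OCc2ccccc2)cc1OCc1ccccc1
F6 | step 14 | racemic 5,7-bis(benzyloxy)-2-(4-(benzyloxy)-3-{2-(benzyloxy)-5-[5,7-bis(benzyloxy)-4-oxo-4H-chromen-2-yl]phenyl}phenyl)-2,3-dihydro-4H-chromen-4-one | O=C1CC(c2ccc(OCc3ccccc3)c(-c3cc(-c4cc(=O)c5c(OCc6ccccc6)cc(OCc6ccccc6)cc5o4)ccc3OCc3ccccc3)c2)Oc2cc(OCc3ccccc3)cc(OCc3ccccc3)c21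
F7 | step 14 | (2R)-5,7-bis(benzyloxy)-2-(4-(benzyloxy)-3-{2-(benzyloxy)-5-[5,7-bis(benzyloxy)-4-oxo-4H-chromen-2-yl]phenyl}phenyl)-2,3-dihydro-4H-chromen-4-one | O=C1C[C@H](c2ccc(OCc3ccccc3)c(-c3cc(-c4cc(=O)c5c(OCc6ccccc6)cc(OCc6ccccc6)cc5o4)ccc3OCc3ccccc3)c2)Oc2cc(OCc3ccccc3)cc(OCc3ccccc3)c21
F8 | step 10 | 4-(benzyloxy)-3-[2-(benzyloxy)-5-bromophenyl]benzoic acid | OC(=O)c1ccc(OCc2ccccc2)c(-c2cc(Br)ccc2OCc2ccccc2)c1
F9 | step 10 | 2-acetyl-3,5-bis(benzyloxy)phenyl 4-(benzyloxy)-3-[2-(benzyloxy)-5-bromophenyl]benzoate | CC(=O)c1c(OC(=O)c2ccc(OCc3ccccc3)c(-c3cc(Br)ccc3OCc3ccccc3)c2)cc(OCc2ccccc2)cc1OCc1ccccc1
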